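**Retrosynthetic overview**

1. Target 34 ⇐ acetylation and C1–OH-directed hydrogenation of C9=C11 ⇐ diene 31, whose ring B (C5–C6–C7–C8–C9–C10) is closed last by a formate-terminated 6-exo Heck cyclization of dienyl triflate 30 (C9–C10 bond).
2. Enabling feature: C10 is a quaternary carbon that bears a methyl group and lies between ring A (C1, C5) and C9 of ring C. The C10–CH3 unit can therefore be carried as an exocyclic C10=CH2 on the ε-lactone (ring A) and C9 as an alkenyl triflate carbon of ring C, held five atoms apart by the C5–C6–C7–C8 tether.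
3. 30 ⇐ spiro-annulation of vinyl epoxide 26 (C9–OH-directed epoxidation) with the preformed furanone ester 19; ring C comes from (S)-carvone, and quaternary C8 from two α′-alkylations, the first of which joins ring A triflate 10.
4. 10 ⇐ homogeraniol by Shi epoxidation, titanocene radical cyclization, Baeyer–Villiger ring expansion to the ε-lactone and SeO2 oxidation at C1.
5. Order of ring formation: ring A (carbocycle, then ε-lactone), furanone ring (in 19), ring C taken from carvone, spiro γ-lactone, ring B.

Key step: step 22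

Remark on numbering: atom numbers follow the target (C1 = CH–OAc, C3 = ring A lactone C=O, C4 = CMe2, C5/C10 shared by rings A and B, C8/C9 shared by rings B and C, C13 = C–Me of the ring C alkene, C14 and C16 = spiro carbons, C15 = lactone CH2).
Assumption: homogeraniol (1) and ethyl 2-methylbuta-2,3-dienoate (17) are taken as purchasable (1 is otherwise three known steps from geraniol).

**Route**

Step 1
Reactants: 1 homogeraniol [(3E)-4,8-dimethylnona-3,7-dien-1-ol]
Product: 2 homogeranyl TBS ether
Conditions: TBSCl, imidazole, DMF, 0 °C to rt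
Reagents that add atoms: tert-butyldimethylsilyl chloride, CC(C)(C)[Si](C)(C)Cl
Why: Standard silylation of a primary alcohol; the ether survives the oxidations that follow and can later be removed beside a TIPS ether.

Step 2
Reactants: 2 homogeranyl TBS ether
Product: 3 (R)-7,8-epoxyhomogeranyl TBS ether
Conditions: D-fructose-derived ketone catalyst (1,2:4,5-di-O-isopropylidene-β-D-erythro-hexo-2,3-diulo-2,6-pyranose, 0.3 equiv), KHSO5 (triple salt), K2CO3, Bu4NHSO4, MeCN/dimethoxymethane/aqueous borate buffer (pH 10.5), 0 °C, stopped at partial conversion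
Reagents that add atoms: potassium peroxymonosulfate, [K+].[O-]S(=O)(=O)OO
Why: Shi epoxidation; the chiral dioxirane should attack the terminal trisubstituted alkene (more accessible, and not deactivated by the homoallylic silyloxy group) through a spiro transition state to give the (R)-epoxide.

Step 3
Reactants: 3 (R)-7,8-epoxyhomogeranyl TBS ether
Product: 4 (1R,3S)-cyclohexanol with exocyclic methylene
Conditions: Cp2TiCl2 (2.2 equiv), Mn dust, THF, rt; then brief dilute aqueous HCl
Reagents that add atoms: none
Why: Titanocene-mediated radical epoxide cyclization; trivalent titanium opens the epoxide to the tertiary C4 radical, 6-endo closure through a chair with the C3–O and C5 side chain equatorial sets C5 (S) from the retained C3 (R), and the tertiary C10 radical is captured by a second trivalent titanium and leaves as the exocyclic alkene by β-hydride elimination.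

Step 4
Reactants: 4 (1R,3S)-cyclohexanol with exocyclic methylene
Product: 5 (3S)-cyclohexanone
Conditions: Dess–Martin periodinane, NaHCO3, CH2Cl2, rt
Reagents that add atoms: none
Why: Dess–Martin oxidation gives the ketone for ring expansion under buffered conditions that leave the alkene and silyl ether untouched; the C3 stereocentre is deliberately erased.

Step 5
Reactants: 5 (3S)-cyclohexanone
Product: 6 (6S)-ε-lactone (ring A)
Conditions: bis(trimethylsilyl) peroxide (1.5 equiv), TMSOTf (10 mol %), CH2Cl2, −78 to −40 °C; pyridine quench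
Reagents that add atoms: bis(trimethylsilyl) peroxide, C[Si](C)(C)OO[Si](C)(C)C
Why: Baeyer–Villiger oxidation in which the quaternary C4 migrates; the aprotic silyl peroxide system should not epoxidize the 1,1-disubstituted alkene, and C5 is not touched.

Step 6
Reactants: 6 (6S)-ε-lactone
Product: 7 (4R,6S)-lactone C1 alcohol
Conditions: SeO2 (0.5 equiv), t-BuOOH (3 equiv), CH2Cl2, 0 °C to rt
Reagents that add atoms: tert-butyl hydroperoxide, CC(C)(C)OO
Why: SeO2 allylic oxidation (ene reaction, then 2,3-shift) at the only allylic methylene, C1; the enophile should approach the alkene face opposite the C5 side chain, placing the new hydroxyl trans to that chain (1R), as in related exo-methylene terpenoids.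

Step 7
Reactants: 7 (4R,6S)-lactone C1 alcohol
Product: 8 C1 TIPS ether
Conditions: TIPSOTf, 2,6-lutidine, CH2Cl2, −78 to 0 °C
Reagents that add atoms: triisopropylsilyl triflate, CC(C)[Si](C(C)C)(C(C)C)OS(=O)(=O)C(F)(F)F
Why: Silyl triflate silylation of the hindered allylic alcohol gives a TIPS ether that is inert to enolates and to zerovalent palladium and outlasts both TBS ethers.

Step 8
Reactants: 8 C1 TIPS ether
Product: 9 primary alcohol
Conditions: HF·pyridine, pyridine, THF, 0 °C
Reagents that add atoms: none
Why: Buffered HF·pyridine cleaves the unhindered primary TBS ether much faster than the secondary TIPS ether and does not open the lactone.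

Step 9
Reactants: 9 primary alcohol
Product: 10 primary triflate
Conditions: Tf2O, 2,6-lutidine, CH2Cl2, −78 °C; used at once after cold work-up
Reagents that add atoms: triflic anhydride, O=S(=O)(OS(=O)(=O)C(F)(F)F)C(F)(F)F
Why: Triflation of the primary alcohol gives an electrophile reactive enough to alkylate a lithium enolate at −78 °C.

Step 10
Reactants: 11 (S)-carvone
Product: 13 (1S)-4-methyl-5-oxocyclohex-3-en-1-yl acetate, via methoxy hydroperoxide 12 (not isolated)
Conditions: O3, CH2Cl2/MeOH, NaHCO3, −78 °C (indicator dye end point); then Ac2O, Et3N, DMAP (cat.), CH2Cl2, −15 °C to rt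
Reagents that add atoms: ozone, [O-][O+]=O; methanol, CO
Why: Ozone cleaves the isolated 1,1-disubstituted alkene in preference to the conjugated one, and the acetylated methoxy hydroperoxide undergoes Criegee rearrangement with retention at the migrating ring carbon, so the acetyl group of 13 is the former isopropenyl carbon pair and the (S) centre becomes the future C9 oxygen.

Step 11
Reactants: 13 (1S)-4-methyl-5-oxocyclohex-3-en-1-yl acetate
Product: 14 (5S)-5-hydroxy-2-methylcyclohex-2-en-1-one
Conditions: HCl (from AcCl, 0.3 equiv), MeOH, 0 °C to rt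
Reagents that add atoms: none
Why: Acid-catalysed transesterification removes the acetate without forming the enolate that would eliminate the β-acyloxy group; the stereocentre is not affected.

Step 12
Reactants: 14 (5S)-5-hydroxy-2-methylcyclohex-2-en-1-one
Product: 15 (5S)-5-(tert-butyldimethylsilyloxy)-2-methylcyclohex-2-en-1-one
Conditions: TBSCl, imidazole, DMF, 0 °C to rt
Reagents that add atoms: tert-butyldimethylsilyl chloride, CC(C)(C)[Si](C)(C)Cl
Why: Standard silylation; the bulky silyloxy group is the control element for the two α′-alkylations and a poor leaving group from the enolate.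

Step 13
Reactants: 16 ethyl glycolate; 17 ethyl 2-methylbuta-2,3-dienoate
Product: 19 ethyl 4,5-dimethyl-3-oxo-2,3-dihydrofuran-2-carboxylate, via oxa-Michael adduct 18 (not isolated)
Conditions: NaH (2.1 equiv), THF, 0 °C to rt; then 1 M HCl
Reagents that add atoms: none
Why: The alkoxide adds to the central allene carbon (oxa-Michael) and the α-alkoxy ester carbanion of 18 closes by a 5-exo-trig Dieckmann condensation, driven by deprotonation of the acidic product; the C2 centre is enolizable and carries no stereochemical information.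

Step 14
Reactants: 15 (5S)-5-(tert-butyldimethylsilyloxy)-2-methylcyclohex-2-en-1-one; 10 primary triflate
Product: 21 monoalkylated enone (8R,9S), via lithium enolate 20 (not isolated)
Conditions: LiN(i-Pr)2 (1.1 equiv to 15), THF, −78 °C; then 10 (0.8 equiv), THF, −78 to −45 °C
Reagents that add atoms: none
Why: Kinetic α′-enolate alkylation; the primary triflate reacts at low temperature, where the β-silyloxy enolate does not eliminate and the lactone is not attacked, and it enters anti to the adjacent silyloxy group (chain trans to C9–O).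

Step 15
Reactants: 21 monoalkylated enone (8R,9S)
Product: 23 C8-quaternary enone (8S,9S), via lithium enolate 22 (not isolated)
Conditions: LiN(i-Pr)2 (1.15 equiv), THF, −78 °C; then MeI (5 equiv), DMPU, −78 to −40 °C
Reagents that add atoms: iodomethane, CI
Why: Second α′-alkylation; the ketone α′-hydrogen is removed faster than the less acidic lactone α-hydrogens, and iodomethane again approaches anti to the C9 silyloxy group, so the methyl group ends trans and the C7 chain cis to the C9 oxygen, which fixes quaternary C8.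

Step 16
Reactants: 23 C8-quaternary enone (8S,9S)
Product: 24 exocyclic diene (C14=C15 and C12=C13)
Conditions: Zn, CH2Br2, TiCl4, THF, 0 °C to rt
Reagents that add atoms: dibromomethane, BrCBr
Why: Takai–Lombardo methylenation; the non-basic gem-dimetallic reagent methylenates the hindered enone carbonyl without enolization and tolerates the lactone and silyl ethers.

Step 17
Reactants: 24 exocyclic diene
Product: 25 dienol (free C9–OH)
Conditions: HF·pyridine, pyridine, THF, 0 °C to rt
Reagents that add atoms: none
Why: The secondary TBS ether is cleaved selectively beside the bulkier TIPS ether under buffered HF conditions, which are mild enough for the diene.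

Step 18
Reactants: 25 dienol
Product: 26 vinyl spiro-epoxide (14R)
Conditions: VO(acac)2 (5 mol %), t-BuOOH (1.5 equiv), 2,6-lutidine, CH2Cl2, 0 °C
Reagents that add atoms: tert-butyl hydroperoxide, CC(C)(C)OO
Why: Hydroxyl-directed vanadium epoxidation; the homoallylic C9–OH delivers oxygen to the near face of the proximal exocyclic C14=C15 alkene, so the epoxide oxygen is cis to C9–OH and to the C7 chain, while the undirected C12=C13 and C10=CH2 alkenes should react much more slowly.

Step 19
Reactants: 26 vinyl spiro-epoxide (14R); 19 ethyl 4,5-dimethyl-3-oxo-2,3-dihydrofuran-2-carboxylate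
Product: 28 spirolactone alcohol (14R,16R), via hydroxy ester 27 (not isolated)
Conditions: 19 (2 equiv), Cs2CO3 (0.5 equiv), DMF, 60 °C
Reagents that add atoms: none
Why: Acetoacetic-ester-type epoxide annulation; the stabilized enolate opens the epoxide at the unhindered CH2 (C15), the tertiary C14 alkoxide closes the γ-lactone onto the ethyl ester with C14 retained from the epoxide, and C16 should settle with the furanone ring oxygen rather than its carbonyl next to quaternary C8, because the doubly activated C16–C(=O)O bond can reopen and reclose (retro-Claisen/Claisen) under the basic conditions.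

Step 20
Reactants: 28 spirolactone alcohol
Product: 29 spirolactone C9 ketone
Conditions: Dess–Martin periodinane, NaHCO3, CH2Cl2, 0 °C to rt
Reagents that add atoms: none
Why: Buffered Dess–Martin oxidation of the hindered secondary alcohol gives the β,γ-unsaturated ketone without acid or base that would move the alkene into conjugation.

Step 21
Reactants: 29 spirolactone C9 ketone
Product: 30 dienyl triflate
Conditions: Tf2O (1.5 equiv), 2,6-di-tert-butyl-4-methylpyridine (2 equiv), CH2Cl2, 0 °C to rt
Reagents that add atoms: triflic anhydride, O=S(=O)(OS(=O)(=O)C(F)(F)F)C(F)(F)F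
Why: Enol triflate formation by O-triflation of the ketone and loss of a C11 proton to the hindered pyridine avoids a free dienolate, which would expel the allylic lactone carboxylate; C8 is quaternary, so only C11 can be deprotonated.

Step 22
Reactants: 30 dienyl triflate
Product: 31 ring-B-closed diene TIPS ether (10R as named here)
Conditions: Pd(OAc)2 (10 mol %), PPh3 (25 mol %), HCO2Na (3 equiv), Et4NCl (1 equiv), DMF, 60 °C
Reagents that add atoms: none
Why: Zerovalent palladium (from Pd(OAc)2 and PPh3) inserts into the C9–OTf bond, the alkenylpalladium adds syn across the tethered 1,1-disubstituted C10=CH2 alkene, and the resulting neopentyl alkylpalladium, which has no β-hydrogen, is reduced by formate so that the former methylene becomes the C10 methyl group. The closest known reaction type is the formate-terminated (reductive) intramolecular Heck cyclization used to build congested quaternary carbons. Ring B closes in the 6-exo-trig mode by C9–C10 bond formation, and C9 stays sp2, so the B/C ring fusion is left to be set afterwards. The new stereocentre C10 is controlled by the resident C5 centre: in the chair-like transition state the C5–C6 tether bond and the larger ring A branch (C1 with its silyloxy group) lie equatorial on the forming ring and the CH2–Pd carbon is axial and anti to C5–H, which should give the trans A/B fusion. The step needs exo regioselectivity, this facial selectivity, and oxidative addition at the alkenyl triflate in preference to the two allylic C–O bonds; the tether length, the fast insertion of zerovalent palladium into alkenyl triflates at 60 °C and the rapid formate capture of the neopentyl palladium species are meant to secure them.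

Step 23
Reactants: 31 ring-B-closed diene TIPS ether
Product: 32 diene C1 alcohol
Conditions: Bu4NF, AcOH, THF, 0 °C to rt
Reagents that add atoms: none
Why: Fluoride cleaves the TIPS ether, and acetic acid buffering protects the lactones and the tertiary allylic C14–O bond.

Step 24
Reactants: 32 diene C1 alcohol
Product: 33 deacetyl target (9S)
Conditions: [Ir(cod)(PCy3)(py)]PF6 (10 mol %), H2 (1 atm), CH2Cl2, 0 °C to rt
Reagents that add atoms: none
Why: Hydroxyl-directed hydrogenation with a cationic iridium catalyst; the homoallylic C1–OH binds the metal and delivers hydrogen to the proximal C9=C11 alkene from the face opposite both angular methyl groups (trans B/C fusion), while the remote C12=C13 alkene next to the spiro centre should react much more slowly.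

Step 25
Reactants: 33 deacetyl target
Product: 34 target (CNP0131208.1)
Conditions: Ac2O, DMAP, pyridine, CH2Cl2, rt
Reagents that add atoms: acetic anhydride, CC(=O)OC(C)=O
Why: DMAP-catalysed acetylation of the hindered secondary C1 alcohol; no stereocentre is touched.

**Compound list**

1 | (3E)-4,8-dimethylnona-3,7-dien-1-ol (homogeraniol) | CC(C)=CCC/C(C)=C/CCO | starting material
2 | tert-butyl{[(3E)-4,8-dimethylnona-3,7-dien-1-yl]oxy}dimethylsilane | CC(C)=CCC/C(C)=C/CCO[Si](C)(C)C(C)(C)C | intermediate
3 | tert-butyl({(3E)-6-[(2R)-3,3-dimethyloxiran-2-yl]-4-methylhex-3-en-1-yl}oxy)dimethylsilane | CC1(C)O[C@@H]1CC/C(C)=C/CCO[Si](C)(C)C(C)(C)C | intermediate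
4 | (1R,3S)-3-[2-(tert-butyldimethylsilyloxy)ethyl]-2,2-dimethyl-4-methylidenecyclohexan-1-ol | O[C@@H]1CCC(=C)[C@H](CCO[Si](C)(C)C(C)(C)C)C1(C)C | intermediate
5 | (3S)-3-[2-(tert-butyldimethylsilyloxy)ethyl]-2,2-dimethyl-4-methylidenecyclohexan-1-one | O=C1CCC(=C)[C@H](CCO[Si](C)(C)C(C)(C)C)C1(C)C | intermediate
6 | (6S)-6-[2-(tert-butyldimethylsilyloxy)ethyl]-7,7-dimethyl-5-methylideneoxepan-2-one | O=C1CCC(=C)[C@H](CCO[Si](C)(C)C(C)(C)C)C(C)(C)O1 | intermediate
7 | (4R,6S)-6-[2-(tert-butyldimethylsilyloxy)ethyl]-4-hydroxy-7,7-dimethyl-5-methylideneoxepan-2-one | O[C@@H]1CC(=O)OC(C)(C)[C@@H](CCO[Si](C)(C)C(C)(C)C)C1=C | intermediate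
8 | (4R,6S)-6-[2-(tert-butyldimethylsilyloxy)ethyl]-7,7-dimethyl-5-methylidene-4-(triisopropylsilyloxy)oxepan-2-one | CC(C)[Si](C(C)C)(C(C)C)O[C@@H]1CC(=O)OC(C)(C)[C@@H](CCO[Si](C)(C)C(C)(C)C)C1=C | intermediate
9 | (4R,6S)-6-(2-hydroxyethyl)-7,7-dimethyl-5-methylidene-4-(triisopropylsilyloxy)oxepan-2-one | CC(C)[Si](C(C)C)(C(C)C)O[C@@H]1CC(=O)OC(C)(C)[C@@H](CCO)C1=C | intermediate
10 | 2-[(3S,5R)-2,2-dimethyl-4-methylidene-7-oxo-5-(triisopropylsilyloxy)oxepan-3-yl]ethyl trifluoromethanesulfonate | CC(C)[Si](C(C)C)(C(C)C)O[C@@H]1CC(=O)OC(C)(C)[C@@H](CCOS(=O)(=O)C(F)(F)F)C1=C | intermediate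
11 | (S)-carvone [(5S)-2-methyl-5-(prop-1-en-2-yl)cyclohex-2-en-1-one] | CC1=CC[C@@H](CC1=O)C(C)=C | starting material
12 | (5S)-5-(1-hydroperoxy-1-methoxyethyl)-2-methylcyclohex-2-en-1-one (epimers at the peroxy carbon) | CC1=CC[C@@H](CC1=O)C(C)(OC)OO | intermediate
13 | (1S)-4-methyl-5-oxocyclohex-3-en-1-yl acetate | CC1=CC[C@@H](CC1=O)OC(C)=O | intermediate
14 | (5S)-5-hydroxy-2-methylcyclohex-2-en-1-one | CC1=CC[C@@H](CC1=O)O | intermediate
15 | (5S)-5-(tert-butyldimethylsilyloxy)-2-methylcyclohex-2-en-1-one | CC1=CC[C@@H](CC1=O)O[Si](C)(C)C(C)(C)C | intermediate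
16 | ethyl glycolate | CCOC(=O)CO | starting material
17 | ethyl 2-methylbuta-2,3-dienoate | CCOC(=O)C(C)=C=C | starting material
18 | ethyl 3-(2-ethoxy-2-oxoethoxy)-2-methylbut-2-enoate (E/Z) | CCOC(=O)COC(C)=C(C)C(=O)OCC | intermediate
19 | ethyl 4,5-dimethyl-3-oxo-2,3-dihydrofuran-2-carboxylate (in equilibrium with the 3-hydroxyfuran tautomer) | CCOC(=O)C1OC(C)=C(C)C1=O | intermediate
20 | lithium cross-conjugated dienolate of 15 (O–C14=C8, C12=C13; 9S) | CC1=CC[C@H](O[Si](C)(C)C(C)(C)C)C=C1O[Li] | intermediate
21 | (4R,6S)-6-{2-[(1R,6S)-6-(tert-butyldimethylsilyloxy)-3-methyl-2-oxocyclohex-3-en-1-yl]ethyl}-7,7-dimethyl-5-methylidene-4-(triisopropylsilyloxy)oxepan-2-one | CC(C)[Si](C(C)C)(C(C)C)O[C@@H]1CC(=O)OC(C)(C)[C@@H](CC[C@@H]2[C@@H](O[Si](C)(C)C(C)(C)C)CC=C(C)C2=O)C1=C | intermediate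
22 | lithium enolate of 21 (O–C14=C8 tetrasubstituted; 1R,5S,9S) | CC(C)[Si](C(C)C)(C(C)C)O[C@@H]1CC(=O)OC(C)(C)[C@@H](CCC2=C(O[Li])C(C)=CC[C@@H]2O[Si](C)(C)C(C)(C)C)C1=C | intermediate
23 | (4R,6S)-6-{2-[(1S,6S)-6-(tert-butyldimethylsilyloxy)-1,3-dimethyl-2-oxocyclohex-3-en-1-yl]ethyl}-7,7-dimethyl-5-methylidene-4-(triisopropylsilyloxy)oxepan-2-one | CC(C)[Si](C(C)C)(C(C)C)O[C@@H]1CC(=O)OC(C)(C)[C@@H](CC[C@@]2(C)[C@@H](O[Si](C)(C)C(C)(C)C)CC=C(C)C2=O)C1=C | intermediate
24 | (4R,6S)-6-{2-[(1R,6S)-6-(tert-butyldimethylsilyloxy)-1,3-dimethyl-2-methylidenecyclohex-3-en-1-yl]ethyl}-7,7-dimethyl-5-methylidene-4-(triisopropylsilyloxy)oxepan-2-one | CC(C)[Si](C(C)C)(C(C)C)O[C@@H]1CC(=O)OC(C)(C)[C@@H](CC[C@@]2(C)[C@@H](O[Si](C)(C)C(C)(C)C)CC=C(C)C2=C)C1=C | intermediate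
25 | (4R,6S)-6-{2-[(1R,6S)-6-hydroxy-1,3-dimethyl-2-methylidenecyclohex-3-en-1-yl]ethyl}-7,7-dimethyl-5-methylidene-4-(triisopropylsilyloxy)oxepan-2-one | CC(C)[Si](C(C)C)(C(C)C)O[C@@H]1CC(=O)OC(C)(C)[C@@H](CC[C@@]2(C)[C@@H](O)CC=C(C)C2=C)C1=C | intermediate
26 | (4R,6S)-6-{2-[(3R,7S,8S)-7-hydroxy-4,8-dimethyl-1-oxaspiro[2.5]oct-4-en-8-yl]ethyl}-7,7-dimethyl-5-methylidene-4-(triisopropylsilyloxy)oxepan-2-one | CC(C)[Si](C(C)C)(C(C)C)O[C@@H]1CC(=O)OC(C)(C)[C@@H](CC[C@@]2(C)[C@@H](O)CC=C(C)[C@]23CO3)C1=C | intermediate
27 | ring-opened hydroxy ester: C15–C16 bond formed between ring C (free C9–OH and C14–OH) and C2 of the ethyl furanone-2-carboxylate; lactone not yet closed (1R,5S,8S,9S,14R,16R) | CC(C)[Si](C(C)C)(C(C)C)O[C@@H]1CC(=O)OC(C)(C)[C@@H](CC[C@@]2(C)[C@@H](O)CC=C(C)[C@]2(O)C[C@]3(OC(C)=C(C)C3=O)C(=O)OCC)C1=C | intermediate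
28 | 9,10-seco alcohol (1R,5S,8S,9S,14R,16R): ring A lactone (C1–OTIPS, C10=CH2) joined through C6–C7 to C8 of ring C (C9–OH, C12=C13), C14 spiro to the γ-lactone, C16 spiro to the 4,5-dimethylfuran-3(2H)-one | CC(C)[Si](C(C)C)(C(C)C)O[C@@H]1CC(=O)OC(C)(C)[C@@H](CC[C@@]2(C)[C@@H](O)CC=C(C)[C@]23C[C@]4(OC(C)=C(C)C4=O)C(=O)O3)C1=C | intermediate
29 | 9,10-seco C9 ketone (1R,5S,8R,14R,16R), otherwise as 28 | CC(C)[Si](C(C)C)(C(C)C)O[C@@H]1CC(=O)OC(C)(C)[C@@H](CC[C@@]2(C)C(=O)CC=C(C)[C@]23C[C@]4(OC(C)=C(C)C4=O)C(=O)O3)C1=C | intermediate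
30 | 9,10-seco dienyl triflate (1R,5S,8R,14R,16R): C9(OTf)=C11–C12=C13, otherwise as 28 | CC(C)[Si](C(C)C)(C(C)C)O[C@@H]1CC(=O)OC(C)(C)[C@@H](CC[C@@]2(C)C(OS(=O)(=O)C(F)(F)F)=CC=C(C)[C@]23C[C@]4(OC(C)=C(C)C4=O)C(=O)O3)C1=C | intermediate
31 | pentacyclic 9(11),12-diene, C1 TIPS ether (1R,5S,8S,10R,14R,16R) | CC(C)[Si](C(C)C)(C(C)C)O[C@@H]1CC(=O)OC(C)(C)[C@H]2CC[C@@]3(C)C(=CC=C(C)[C@]34C[C@]3(OC(C)=C(C)C3=O)C(=O)O4)[C@@]21C | intermediate
32 | pentacyclic 9(11),12-diene C1 alcohol (1R,5S,8S,10R,14R,16R) | O[C@@H]1CC(=O)OC(C)(C)[C@H]2CC[C@@]3(C)C(=CC=C(C)[C@]34C[C@]3(OC(C)=C(C)C3=O)C(=O)O4)[C@@]21C | intermediate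
33 | deacetyl target, C1 alcohol (1R,5S,8S,9S,10S,14R,16R) | O[C@@H]1CC(=O)OC(C)(C)[C@H]2CC[C@@]3(C)[C@@H](CC=C(C)[C@]34C[C@]3(OC(C)=C(C)C3=O)C(=O)O4)[C@@]21C | intermediate
34 | CNP0131208.1, C1 acetate (1R,5S,8S,9S,10S,14R,16R) | CC(=O)O[C@@H]1CC(=O)OC(C)(C)[C@H]2CC[C@@]3(C)[C@@H](CC=C(C)[C@]34C[C@]3(OC(C)=C(C)C3=O)C(=O)O4)[C@@]21C | target

**Step count**

Total: 25 steps. Longest linear sequence: 21 steps (steps 1–9, then 14–25).

**Steps most likely to fail**

Step 22 (key step). The carbopalladation may show poor facial selectivity at C10 (cis A/B fusion). Zerovalent palladium may also ionise the allylic C14–O lactone bond, or formate may reduce the alkenylpalladium before it cyclises. Fallback, from 30 back to 31: the closure would be moved from carbopalladation to radical capture. Hydrogen atom transfer from an iron hydride (Fe(acac)3, PhSiH3) to C10=CH2 gives the tertiary C10 radical, which is intercepted by the alkenylnickel species formed from the triflate (NiBr2(diglyme), 4,4′-di-tert-butyl-2,2′-bipyridine, Mn powder, DMPU), a Markovnikov hydroalkenylation of the olefin hydroarylation type. The early radical step does not need the strained syn-insertion geometry; competing hydrogen atom transfer to the diene would have to be watched. This path makes no new compound (F0).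

Step 19. The hindered spiro-epoxide may open slowly, the enolate may attack at C12 with allylic transposition or alkylate on oxygen, and control of the spiro centre C16 is weak. Fallback, from 26 back to 28: the epoxide would be opened at C15 with the lithium enolate of 2,2-dimethyl-1,3-dioxolan-4-one (LiN(i-Pr)2, THF/DMPU). The C14 alkoxide then closes onto the dioxolanone carbonyl with loss of acetone to give the α-hydroxy spirolactone F1 (C16 epimers, of no consequence). Oxa-Michael addition of the C16 hydroxyl to allenoate 17 (PMe3 cat.) gives the β-alkoxy enoate F2. LiN(SiMe3)2 then effects a 5-exo Dieckmann closure of the lactone enolate onto the enoate ester; the new C16–C(=O) bond forms on the lactone face away from quaternary C8, which sets C16 kinetically and delivers 28.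

Step 24. The conjugated diene may be reduced at the wrong double bond, by 1,4-addition, or twice. Fallback, from 31 back to 33: the more accessible C12=C13 alkene would be masked as its epoxide F3 (mCPBA, NaHCO3). The now isolated, hindered C9=C11 alkene would be reduced under thermodynamic control by hydrogen atom transfer (Mn(dpm)3, PhSiH3, t-BuOOH, i-PrOH) to the trans-fused F4. Oxygen transfer to PPh3 catalysed by MeReO3 would restore the C12=C13 alkene in F5, and fluoride removal of the TIPS group as in step 23 rejoins the route at 33.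

**Further compounds**

F0 | step 22 | none | none
F1 | step 19 | α-hydroxy spirolactone (C16–OH, C16 epimers; otherwise as 28 without the furanone) | CC(C)[Si](C(C)C)(C(C)C)O[C@@H]1CC(=O)OC(C)(C)[C@@H](CC[C@@]2(C)[C@@H](O)CC=C(C)[C@]23CC(O)C(=O)O3)C1=C
F2 | step 19 | β-alkoxy enoate: C16–O–C(Me)=C(Me)–CO2Et on the spirolactone (C16 epimers) | CC(C)[Si](C(C)C)(C(C)C)O[C@@H]1CC(=O)OC(C)(C)[C@@H](CC[C@@]2(C)[C@@H](O)CC=C(C)[C@]23CC(OC(C)=C(C)C(=O)OCC)C(=O)O3)C1=C
F3 | step 24 | 12,13-epoxide of 31 (epoxide face of no consequence) | CC(C)[Si](C(C)C)(C(C)C)O[C@@H]1CC(=O)OC(C)(C)[C@H]2CC[C@@]3(C)C(=CC5OC5(C)[C@]34C[C@]3(OC(C)=C(C)C3=O)C(=O)O4)[C@@]21C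
F4 | step 24 | 9,11-dihydro-12,13-epoxide (9S, trans B/C), C1 TIPS ether | CC(C)[Si](C(C)C)(C(C)C)O[C@@H]1CC(=O)OC(C)(C)[C@H]2CC[C@@]3(C)[C@@H](CC5OC5(C)[C@]34C[C@]3(OC(C)=C(C)C3=O)C(=O)O4)[C@@]21C
F5 | step 24 | C1 TIPS ether of 33 | CC(C)[Si](C(C)C)(C(C)C)O[C@@H]1CC(=O)OC(C)(C)[C@H]2CC[C@@]3(C)[C@@H](CC=C(C)[C@]34C[C@]3(OC(C)=C(C)C3=O)C(=O)O4)[C@@]21C
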